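## Retrosynthetic overview

1. The target comes from the methyl ester of the same (S)-dihydrobenzofuran by a final double MeMgBr addition; that ester comes from its 4-O-prenyl isomer by a clay 1,3-shift that moves prenyl from O4 to C5.
2. The dihydrofuran O1–C2 bond is closed by an intramolecular Mitsunobu reaction (inversion) of an (R)-aryl-lactate. The para oxygen is blocked as the prenyl ether, so only the oxygen next to the ketone can cyclise.
3. The key C3–C3a bond is made by a visible-light decarboxylative C–H alkylation of the acylphloroglucinolate with a redox-active ester of D-malic acid, which supplies the stereocentre.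
4. The acylphloroglucinol comes from phloroglucinol and 3-(4-methoxyphenyl)propanoic acid (Friedel–Crafts), followed by para-selective O-prenylation.
5. Ring order: both benzene rings are bought; the dihydrofuran is the only ring made (step 5), after the key C–C bond (step 4).

Assumption: D-(+)-malic acid (6, the R enantiomer) is taken as an inexpensive commercial chiral-pool acid; step 3 is a two-stage, one-flask operation counted as one step.

## Route

Step 1
Reactants: 1 phloroglucinol; 2 3-(4-methoxyphenyl)propanoic acid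
Product: 3 1-(2,4,6-trihydroxyphenyl)-3-(4-methoxyphenyl)propan-1-one
Conditions: BF3·OEt2 (as solvent), 85 °C; aq. NaOAc work-up
Reagents that add atoms: none
Why: BF3-mediated Friedel–Crafts C-acylation of phloroglucinol with the free acid stops at the mono-ketone because the product is deactivated as its boron chelate, and the anisole ether is not cleaved by BF3.

Step 2
Reactants: 3 1-(2,4,6-trihydroxyphenyl)-3-(4-methoxyphenyl)propan-1-one; 4 prenyl bromide (1-bromo-3-methylbut-2-ene)
Product: 5 1-{2,6-dihydroxy-4-[(3-methylbut-2-en-1-yl)oxy]phenyl}-3-(4-methoxyphenyl)propan-1-one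
Conditions: K2CO3 (1.1 equiv), acetone, rt
Reagents that add atoms: none
Why: Williamson etherification is selective for the OH para to the ketone (most acidic, not hydrogen-bonded to C=O), which blocks the oxygen that must stay out of the later ring closure and places the prenyl group next to its final carbon.

Step 3
Reactants: 6 D-malic acid [(R)-2-hydroxybutanedioic acid]
Product: 8 1,3-dioxoisoindolin-2-yl 2-[(4R)-2,2-dimethyl-5-oxo-1,3-dioxolan-4-yl]acetate, via acetonide acid 7 (not isolated)
Conditions: 2,2-dimethoxypropane, p-TsOH (cat.), rt, then evaporate; N-hydroxyphthalimide, DIC, DMAP (cat.), CH2Cl2, 0 °C→rt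
Reagents that add atoms: 2,2-dimethoxypropane (COC(C)(C)OC); N-hydroxyphthalimide (O=C1c2ccccc2C(=O)N1O)
Why: Acetalisation ties the α-hydroxy acid into the five-membered dioxolanone, leaving only the β-carboxyl free for Steglich-type esterification to the redox-active ester, and no bond to the bought stereocentre is broken.

Step 4
Reactants: 5 1-{2,6-dihydroxy-4-[(3-methylbut-2-en-1-yl)oxy]phenyl}-3-(4-methoxyphenyl)propan-1-one; 8 1,3-dioxoisoindolin-2-yl 2-[(4R)-2,2-dimethyl-5-oxo-1,3-dioxolan-4-yl]acetate
Product: 10 methyl (2R)-3-{2,4-dihydroxy-3-[3-(4-methoxyphenyl)propanoyl]-6-[(3-methylbut-2-en-1-yl)oxy]phenyl}-2-hydroxypropanoate, via dioxolanone adduct 9 (not isolated)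
Conditions: 5 (2 equiv), Cs2CO3 (2 equiv), DMA, Ar, 456 nm LEDs, 20 °C; then MeOH, 0 °C→rt; AcOH quench
Reagents that add atoms: methanol (CO)
Why: Proposed new method: photochemical decarboxylative ortho-C–H alkylation of an acylphloroglucinolate, in which the caesium phenolate of 5 and the electron-poor phthalimide ester 8 form a coloured donor–acceptor complex, blue light triggers single-electron transfer, the radical anion of 8 loses phthalimide anion and CO2, and the primary alkyl radical combines with the aryloxyl radical (or adds to a second phenolate in an SRN1-type chain) at the only H-bearing ring carbon (the two are equivalent) before tautomerisation restores the arene; the stereocentre is one carbon away from the radical and untouched, and carbonate/methanol then opens the dioxolanone to the methyl ester; the closest known reaction types are donor–acceptor-complex and excited-phenolate C-alkylation of phenols with alkyl iodides, photostimulated SRN1 alkylation of enolates by neopentyl-type radicals, and light-driven decarboxylation of N-acyloxyphthalimides.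

Step 5
Reactants: 10 methyl (2R)-3-{2,4-dihydroxy-3-[3-(4-methoxyphenyl)propanoyl]-6-[(3-methylbut-2-en-1-yl)oxy]phenyl}-2-hydroxypropanoate
Product: 11 methyl (2S)-6-hydroxy-7-[3-(4-methoxyphenyl)propanoyl]-4-[(3-methylbut-2-en-1-yl)oxy]-2,3-dihydro-1-benzofuran-2-carboxylate
Conditions: PPh3, DIAD (betaine pre-formed), THF, −20 °C→rt
Reagents that add atoms: none
Why: Intramolecular Mitsunobu etherification, in which the phenol flanked by the ketone and the side chain (the other neighbouring oxygen is the prenyl ether) displaces the activated α-hydroxy-ester oxygen in a 5-exo-tet SN2 step with clean inversion, converting the (R)-carbinol into the (S)-configured C2.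

Step 6
Reactants: 11 methyl (2S)-6-hydroxy-7-[3-(4-methoxyphenyl)propanoyl]-4-[(3-methylbut-2-en-1-yl)oxy]-2,3-dihydro-1-benzofuran-2-carboxylate
Product: 12 methyl (2S)-4,6-dihydroxy-7-[3-(4-methoxyphenyl)propanoyl]-5-(3-methylbut-2-en-1-yl)-2,3-dihydro-1-benzofuran-2-carboxylate
Conditions: Montmorillonite K10, CH2Cl2, 0 °C→rt
Reagents that add atoms: none
Why: Clay-catalysed 1,3-O→C prenyl shift of an aryl prenyl ether (ion-pair rearrangement) delivers prenyl to C5, the only unsubstituted ring carbon and ortho to the ether oxygen, while the ester, ketone and remote stereocentre are inert to the mild solid acid.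

Step 7
Reactants: 12 methyl (2S)-4,6-dihydroxy-7-[3-(4-methoxyphenyl)propanoyl]-5-(3-methylbut-2-en-1-yl)-2,3-dihydro-1-benzofuran-2-carboxylate
Product: 13 1-[(2S)-4,6-dihydroxy-2-(2-hydroxypropan-2-yl)-5-(3-methylbut-2-en-1-yl)-2,3-dihydro-1-benzofuran-7-yl]-3-(4-methoxyphenyl)propan-1-one
Conditions: MeMgBr (5 equiv), THF, −40→0 °C; aq. NH4Cl
Reagents that add atoms: methylmagnesium bromide (C[Mg]Br)
Why: Double Grignard addition to the electrophilic α-aryloxy ester gives the tertiary alcohol, while the aryl ketone is protected in situ as a magnesium phenoxide chelate conjugated to ortho and para oxido groups (a vinylogous carboxylate), and C2 is not a reaction site and stays S.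

## Compound list

1 | phloroglucinol | Oc1cc(O)cc(O)c1 | starting material
2 | 3-(4-methoxyphenyl)propanoic acid | COc1ccc(CCC(=O)O)cc1 | starting material
3 | 1-(2,4,6-trihydroxyphenyl)-3-(4-methoxyphenyl)propan-1-one | COc1ccc(CCC(=O)c2c(O)cc(O)cc2O)cc1 | intermediate
4 | prenyl bromide (1-bromo-3-methylbut-2-ene) | CC(C)=CCBr | starting material
5 | 1-{2,6-dihydroxy-4-[(3-methylbut-2-en-1-yl)oxy]phenyl}-3-(4-methoxyphenyl)propan-1-one | COc1ccc(CCC(=O)c2c(O)cc(OCC=C(C)C)cc2O)cc1 | intermediate
6 | D-malic acid, (R)-2-hydroxybutanedioic acid | O[C@H](CC(=O)O)C(=O)O | starting material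
7 | 2-[(4R)-2,2-dimethyl-5-oxo-1,3-dioxolan-4-yl]acetic acid | CC1(C)O[C@H](CC(=O)O)C(=O)O1 | intermediate
8 | 1,3-dioxoisoindolin-2-yl 2-[(4R)-2,2-dimethyl-5-oxo-1,3-dioxolan-4-yl]acetate | CC1(C)O[C@H](CC(=O)ON2C(=O)c3ccccc3C2=O)C(=O)O1 | intermediate
9 | (5R)-5-{2,4-dihydroxy-3-[3-(4-methoxyphenyl)propanoyl]-6-[(3-methylbut-2-en-1-yl)oxy]benzyl}-2,2-dimethyl-1,3-dioxolan-4-one | COc1ccc(CCC(=O)c2c(O)cc(OCC=C(C)C)c(C[C@H]3OC(C)(C)OC3=O)c2O)cc1 | intermediate
10 | methyl (2R)-3-{2,4-dihydroxy-3-[3-(4-methoxyphenyl)propanoyl]-6-[(3-methylbut-2-en-1-yl)oxy]phenyl}-2-hydroxypropanoate | COc1ccc(CCC(=O)c2c(O)cc(OCC=C(C)C)c(C[C@@H](O)C(=O)OC)c2O)cc1 | intermediate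
11 | methyl (2S)-6-hydroxy-7-[3-(4-methoxyphenyl)propanoyl]-4-[(3-methylbut-2-en-1-yl)oxy]-2,3-dihydro-1-benzofuran-2-carboxylate | COc1ccc(CCC(=O)c2c(O)cc(OCC=C(C)C)c3c2O[C@H](C(=O)OC)C3)cc1 | intermediate
12 | methyl (2S)-4,6-dihydroxy-7-[3-(4-methoxyphenyl)propanoyl]-5-(3-methylbut-2-en-1-yl)-2,3-dihydro-1-benzofuran-2-carboxylate | COc1ccc(CCC(=O)c2c(O)c(CC=C(C)C)c(O)c3c2O[C@H](C(=O)OC)C3)cc1 | intermediate
13 | 1-[(2S)-4,6-dihydroxy-2-(2-hydroxypropan-2-yl)-5-(3-methylbut-2-en-1-yl)-2,3-dihydro-1-benzofuran-7-yl]-3-(4-methoxyphenyl)propan-1-one (CNP0150199.1) | COc1ccc(CCC(=O)c2c(O)c(CC=C(C)C)c(O)c3c2O[C@H](C(C)(C)O)C3)cc1 | target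

## Step count and risks

Total steps: 7. Longest linear sequence: 6 (steps 1, 2, 4, 5, 6, 7); the malic acid branch (step 3) joins at step 4.

Steps most likely to fail:

**Step 4** (the proposed photochemical C–H alkylation). Risks are O-acylation of the phenolate by 8, aryloxyl dimerisation and double alkylation. The fallback uses known chemistry, sets out from 5 and comes back at 9. Iodination of 5 at the free ring carbon (I2, NaHCO3, THF–H2O, 0 °C) gives 1-{2,6-dihydroxy-3-iodo-4-[(3-methylbut-2-en-1-yl)oxy]phenyl}-3-(4-methoxyphenyl)propan-1-one F1. Nickel-catalysed reductive decarboxylative arylation of the redox-active ester 8 with F1 (NiBr2·glyme, dtbbpy, Zn, DMA, rt) then gives 9, which is methanolysed to 10 as in the second stage of step 4.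

**Step 6** (clay 1,3-shift). Risks are loss of the prenyl group and chroman formation from the ortho-prenylphenol product. The fallback sets out from 11 and comes back at 12. The prenyl ether is cleaved with CeCl3·7H2O/NaI (MeCN, reflux) to methyl (2S)-4,6-dihydroxy-7-[3-(4-methoxyphenyl)propanoyl]-2,3-dihydro-1-benzofuran-2-carboxylate F2. Direct C-prenylation of the only free ring carbon with 4 (NaOMe, 2 equiv, MeOH, 0 °C) then gives 12.

**Step 7** (Grignard addition beside an aryl ketone). Risks are attack on the ketone and enolisation or ring opening at C2. The fallback sets out from 10 and comes back at 13. MeMgBr (6 equiv, THF, −40→0 °C) is added to 10, where the ketone sits between two magnesium phenoxides, giving 1-{3-[(2R)-2,3-dihydroxy-3-methylbutyl]-2,6-dihydroxy-4-[(3-methylbut-2-en-1-yl)oxy]phenyl}-3-(4-methoxyphenyl)propan-1-one F3. Mitsunobu ring closure (PPh3, DIAD, THF; SN2 inversion at the secondary carbinol) gives 1-{(2S)-6-hydroxy-2-(2-hydroxypropan-2-yl)-4-[(3-methylbut-2-en-1-yl)oxy]-2,3-dihydro-1-benzofuran-7-yl}-3-(4-methoxyphenyl)propan-1-one F4. The clay shift of step 6 applied to F4 gives 13.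

Further compounds
F1 | step 4 | 1-{2,6-dihydroxy-3-iodo-4-[(3-methylbut-2-en-1-yl)oxy]phenyl}-3-(4-methoxyphenyl)propan-1-one | COc1ccc(CCC(=O)c2c(O)cc(OCC=C(C)C)c(I)c2O)cc1
F2 | step 6 | methyl (2S)-4,6-dihydroxy-7-[3-(4-methoxyphenyl)propanoyl]-2,3-dihydro-1-benzofuran-2-carboxylate | COc1ccc(CCC(=O)c2c(O)cc(O)c3c2O[C@H](C(=O)OC)C3)cc1
F3 | step 7 | 1-{3-[(2R)-2,3-dihydroxy-3-methylbutyl]-2,6-dihydroxy-4-[(3-methylbut-2-en-1-yl)oxy]phenyl}-3-(4-methoxyphenyl)propan-1-one | COc1ccc(CCC(=O)c2c(O)cc(OCC=C(C)C)c(C[C@@H](O)C(C)(C)O)c2O)cc1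
F4 | step 7 | 1-{(2S)-6-hydroxy-2-(2-hydroxypropan-2-yl)-4-[(3-methylbut-2-en-1-yl)oxy]-2,3-dihydro-1-benzofuran-7-yl}-3-(4-methoxyphenyl)propan-1-one | COc1ccc(CCC(=O)c2c(O)cc(OCC=C(C)C)c3c2O[C@H](C(C)(C)O)C3)cc1
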